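## Retrosynthetic overview

1. The target (3R)-isoflavanone is cut at the C3–C1' bond: ring B is used as the free nucleophilic arene 4-geranylresorcinol, and ring A/C as an enolonium (α-keto cation) equivalent made from the silyl enol ether of 7-hydroxychroman-4-one with a chiral aryl-λ3-iodane. This single step joins the two halves and sets C3.
2. 4-Geranylresorcinol ⇒ resorcinol + geraniol (Friedel–Crafts allylation at C4).
3. Silyl enol ether ⇒ 7-hydroxychroman-4-one (bis-silylation; both silyl groups are lost in the key step and its work-up).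
4. Ring order: no ring is built. Rings A and C arrive fused in the bought chromanone and ring B arrives as resorcinol.

Assumption 1: the enantiomer of the iodane is chosen so that the (3R) product is formed; either one can be made from the corresponding methyl lactate.

Assumption 2: the chiral reagent, C2-symmetric dimethyl 2,2'-{[2-(diacetoxy-λ3-iodanyl)-1,3-phenylene]bis(oxy)}dipropanoate, COC(=O)C(C)Oc1cccc(OC(C)C(=O)OC)c1I(OC(C)=O)OC(C)=O, is treated as a stock reagent and not counted as a step. It is made from 2-iodoresorcinol and enantiopure methyl lactate by Mitsunobu etherification and oxidation with NaBO3·4H2O/AcOH, and its aryl iodide is recovered. 7-Hydroxychroman-4-one is bought.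

## Route

Step 1
Reactants: 1 resorcinol; 2 geraniol
Product: 3 4-geranylresorcinol {4-[(2E)-3,7-dimethylocta-2,6-dien-1-yl]benzene-1,3-diol}
Conditions: 1 (3 equiv), 2 (1 equiv), BF3·OEt2 (0.3 equiv), 1,4-dioxane, rt, 12 h; water wash removes excess 1; chromatography
Reagents that add atoms: none
Why: Friedel–Crafts allylation in which the BF3-activated allylic alcohol reacts through its primary terminus (E geometry kept) at C4 of resorcinol, the unhindered carbon ortho to one OH and para to the other; excess resorcinol suppresses dialkylation, and the minor C2 isomer and chroman by-products are separated (modest yield expected, both reactants are cheap).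

Step 2
Reactants: 4 7-hydroxychroman-4-one
Product: 5 4,7-bis(trimethylsilyloxy)-2H-chromene
Conditions: TMSOTf (2.3 equiv), Et3N (3 equiv), CH2Cl2, 0 °C, 1 h; evaporate, extract into dry pentane, decant from the salt, high vacuum; use at once
Reagents that add atoms: trimethylsilyl trifluoromethanesulfonate, C[Si](C)(C)OS(=O)(=O)C(F)(F)F
Why: silyl enol ether formation by soft enolisation, with C3 the only enolisable position; the phenol is silylated at the same time and serves as a traceless protecting group, and the mild amine base avoids retro-oxa-Michael opening of the pyranone.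

Step 3
Reactants: 5 4,7-bis(trimethylsilyloxy)-2H-chromene; 3 4-geranylresorcinol
Product: 8 (3R)-5'-geranyl-7,2',4'-trihydroxyisoflavanone (CNP0142504.1), via enolonium species 6 (not isolated), via 7-O-trimethylsilyl isoflavanone 7 (not isolated)
Conditions: diacetoxy(aryl)-λ3-iodane of assumption 2 (1.0 equiv; enantiomer chosen for 3R), BF3·OEt2 (2.0 equiv), CH2Cl2, −78 °C, 10 min; 5 (1.05 equiv) dropwise, −78 °C, 5 min; then 3 (2.0 equiv) in CH2Cl2, −78 → −45 °C, 2 h; MeOH/10% aq. citric acid, −45 → 0 °C, 15 min; silica gel chromatography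
Reagents that add atoms: none
Why: Proposed new method: umpolung α-arylation through an enolonium species, in which the BF3-activated trivalent iodine reagent takes the enol oxygen of 5 (silyl group lost to acetate) to give the O-bound iodane enolate 6 with an electrophilic C3; C6 of 3 (para to one OH, ortho to the other, roughly two orders of magnitude more nucleophilic on the Mayr scale than a trisubstituted alkene) attacks C3 in an SN2'-type displacement of the aryl iodide and rearomatises to ketone 7; the C2-symmetric lactate arms, whose ester carbonyls fold onto iodine, shield one face of the enolate so the C–C bond formation itself sets (3R). The closest known chemistry is the racemic α-arylation of ketone silyl enol ethers with electron-rich (hetero)arenes via PhI(OH)OTs/BF3 enolonium species, and the enantioselective α-oxygenation and α-amination of silyl enol ethers with the same lactate-derived λ3-iodanes. The iodane is fully consumed by the slight excess of 5 before the alkenes and phenols of 3 are added, and the cold, mildly acidic quench removes the aryl silyl ether without base, so the α-aryl ketone is not epimerised.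

## Compound list

1 | resorcinol (benzene-1,3-diol) | Oc1cccc(O)c1 | starting material
2 | geraniol [(2E)-3,7-dimethylocta-2,6-dien-1-ol] | CC(C)=CCC/C(C)=C/CO | starting material
3 | 4-geranylresorcinol {4-[(2E)-3,7-dimethylocta-2,6-dien-1-yl]benzene-1,3-diol} | CC(C)=CCC/C(C)=C/Cc1ccc(O)cc1O | intermediate
4 | 7-hydroxychroman-4-one | O=C1CCOc2cc(O)ccc12 | starting material
5 | 4,7-bis(trimethylsilyloxy)-2H-chromene | C[Si](C)(C)OC1=CCOc2cc(O[Si](C)(C)C)ccc12 | intermediate
6 | enolonium species: acetoxy[2,6-bis(2-methoxy-1-methyl-2-oxoethoxy)phenyl]{[7-(trimethylsilyloxy)-2H-chromen-4-yl]oxy}-λ3-iodane, drawn as the covalent acetate (in the flask the acetate is held by BF3); configuration of the lactate arms not encoded in the SMILES here or in assumption 2 | CC(=O)OI(OC1=CCOc2cc(O[Si](C)(C)C)ccc12)c1c(OC(C)C(=O)OC)cccc1OC(C)C(=O)OC | intermediate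
7 | (3R)-3-{5-[(2E)-3,7-dimethylocta-2,6-dien-1-yl]-2,4-dihydroxyphenyl}-7-(trimethylsilyloxy)chroman-4-one | CC(C)=CCC/C(C)=C/Cc1cc([C@@H]2COc3cc(O[Si](C)(C)C)ccc3C2=O)c(O)cc1O | intermediate
8 | (3R)-3-{5-[(2E)-3,7-dimethylocta-2,6-dien-1-yl]-2,4-dihydroxyphenyl}-7-hydroxychroman-4-one (CNP0142504.1) | CC(C)=CCC/C(C)=C/Cc1cc([C@@H]2COc3cc(O)ccc3C2=O)c(O)cc1O | target

## Step count and risk

Total step count: 3 (steps 1 and 2 run in parallel).
Longest linear sequence: 2 steps (1 → 3 → 8, or 4 → 5 → 8).

Steps most likely to fail, most risky first: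

**Step 3.** The risks are low enantioselectivity, attack by a phenol oxygen or a geranyl alkene instead of ring carbon C6, oxidation of the phenol at iodine, and collapse of 6 to 7-hydroxychromone by a 1,2-hydride shift. The fallback sets out from 3 and 5 and comes back at 8. It separates bond formation from stereocontrol. Compound 3 is silylated (TMSCl, Et3N, CH2Cl2) to 1-geranyl-2,4-bis(trimethylsilyloxy)benzene F1, so that no free OH can bind iodine. Compound 5 is turned into the achiral enolonium species with PhI(OH)OTs/BF3·OEt2 at −78 °C, the established racemic form of this coupling, and combined with F1. Citric acid work-up gives racemic 5'-geranyl-7,2',4'-trihydroxyisoflavanone F2. F2 is per-silylated (TMSOTf, Et3N, CH2Cl2, 0 °C) to the tetrakis(trimethylsilyl) enol ether 3-aryl-4-(trimethylsilyloxy)-2H-chromene F3. Catalytic enantioselective protonation of F3 then gives 8, using (S)-3,3'-bis(2,4,6-triisopropylphenyl)-1,1'-binaphthyl-2,2'-diyl N-triflylthiophosphoramide (5 mol%, enantiomer chosen by screening), PhOH (1.1 equiv), toluene, −20 °C → rt, then MeOH/citric acid. C3 is then set by catalyst-controlled proton delivery instead of in the C–C step.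

**Step 1.** The risks are C2 versus C4 regioselectivity, dialkylation, partial E/Z scrambling, and acid-induced chroman formation. The fallback sets out from 1 and 2 and comes back at 3. It replaces the Friedel–Crafts reaction by a regiospecific organometallic SN2 coupling. Compound 1 is monobrominated (NBS, MeCN, −20 °C) to 4-bromoresorcinol F4, which is protected (MOMCl, i-Pr2NEt, CH2Cl2) as 1-bromo-2,4-bis(methoxymethoxy)benzene F5. Compound 2 is converted (PBr3, Et2O, −10 °C) into geranyl bromide F6. Bromine–lithium exchange on F5 (n-BuLi, THF, −78 °C) and allylation with F6 in the presence of CuBr·SMe2 (10 mol%) gives 1-geranyl-2,4-bis(methoxymethoxy)benzene F7. Mild acetal cleavage (cat. HCl, MeOH, rt) returns 3.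

**Step 2.** The risk is that both silyl groups of 5 are labile, so partial loss of the aryl silyl ether makes the stoichiometry against the iodane unreliable. The fallback sets out from 4 and comes back at 8. It changes the protecting-group plan so that every intermediate can be purified. Compound 4 is silylated (TBSCl, imidazole, DMF) to 7-(tert-butyldimethylsilyloxy)chroman-4-one F8, which is chromatographed. Enolisation (TMSOTf, Et3N, CH2Cl2, 0 °C) gives 7-(tert-butyldimethylsilyloxy)-4-(trimethylsilyloxy)-2H-chromene F9. The enolonium arylation with 3 under the conditions of step 3 gives the (3R)-7-O-tert-butyldimethylsilyl isoflavanone F10. Non-basic desilylation (KHF2, MeOH, rt) gives 8 without epimerising C3.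

## Further compounds

F1 | step 3 | 1-[(2E)-3,7-dimethylocta-2,6-dien-1-yl]-2,4-bis(trimethylsilyloxy)benzene | CC(C)=CCC/C(C)=C/Cc1ccc(O[Si](C)(C)C)cc1O[Si](C)(C)C
F2 | step 3 | racemic 3-{5-[(2E)-3,7-dimethylocta-2,6-dien-1-yl]-2,4-dihydroxyphenyl}-7-hydroxychroman-4-one | CC(C)=CCC/C(C)=C/Cc1cc(C2COc3cc(O)ccc3C2=O)c(O)cc1O
F3 | step 3 | 3-{5-[(2E)-3,7-dimethylocta-2,6-dien-1-yl]-2,4-bis(trimethylsilyloxy)phenyl}-4,7-bis(trimethylsilyloxy)-2H-chromene | CC(C)=CCC/C(C)=C/Cc1cc(C2=C(O[Si](C)(C)C)c3ccc(O[Si](C)(C)C)cc3OC2)c(O[Si](C)(C)C)cc1O[Si](C)(C)C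
F4 | step 1 | 4-bromoresorcinol | Oc1ccc(Br)c(O)c1
F5 | step 1 | 1-bromo-2,4-bis(methoxymethoxy)benzene | COCOc1ccc(Br)c(OCOC)c1
F6 | step 1 | geranyl bromide [(2E)-1-bromo-3,7-dimethylocta-2,6-diene] | CC(C)=CCC/C(C)=C/CBr
F7 | step 1 | 1-[(2E)-3,7-dimethylocta-2,6-dien-1-yl]-2,4-bis(methoxymethoxy)benzene | CC(C)=CCC/C(C)=C/Cc1ccc(OCOC)cc1OCOC
F8 | step 2 | 7-(tert-butyldimethylsilyloxy)chroman-4-one | CC(C)(C)[Si](C)(C)Oc1ccc2c(c1)OCCC2=O
F9 | step 2 | 7-(tert-butyldimethylsilyloxy)-4-(trimethylsilyloxy)-2H-chromene | CC(C)(C)[Si](C)(C)Oc1ccc2c(c1)OCC=C2O[Si](C)(C)C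
F10 | step 2 | (3R)-7-(tert-butyldimethylsilyloxy)-3-{5-[(2E)-3,7-dimethylocta-2,6-dien-1-yl]-2,4-dihydroxyphenyl}chroman-4-one | CC(C)=CCC/C(C)=C/Cc1cc([C@@H]2COc3cc(O[Si](C)(C)C(C)(C)C)ccc3C2=O)c(O)cc1O
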